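**Plan**
- Enabling feature: ring C (C8, C9, C11–C14) is a fully substituted hydroxy-isopropyl-p-quinone. C11–C14 with O11, O12, i-Pr-13 and O14 correspond atom for atom to 3-isopropoxy-4-isopropylcyclobutenedione, and C8=C9 is then just an alkene of the seven-membered ring B.
- Retrosynthetic cuts, in order: C7–OAc; C8–C14 (six-electron closure of ring C) and C9–C11 (alkenyl-magnesium to the dione); lactone O–C10 and C4–CH3; C20 (one-carbon ring expansion).
- Forward: ring B by ring expansion of 5-bromo-1-tetralone; the benzene ring becomes ring A by Birch reductive methylation; the γ-lactone closes on C10 under acid; ring C is grown last from the squarate; the C7 acetate, the quinone and O12 are unveiled at the end.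
- Stereochemistry: C4 from the methoxymethylpyrrolidine amide in the Birch methylation; C10 from the one-atom tether to C19; C5 from anti addition across C5=C10; C7 from α-face capture of the benzylic cation, opposite the lactone bridge.

Key step: step 12

Convention: icetexane locants are used throughout (C1–C3 ring A CH2, C4 quaternary, C19 lactone C=O, C5 ring-fusion CH, C6/C7 ring B, C20 the CH2 between C9 and C10; β = face of the lactone oxygen).
Assumption: the (S)-auxiliary is taken to direct methylation of this 2,3-dialkylbenzamide enolate to the face that gives (4S); should its sense be the reverse, the commercial (R)-enantiomer is used with no other change.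

**Route**

Step 1
Reactants: 1 5-bromo-1-tetralone
Product: 2 5-bromo-1-methylidene-1,2,3,4-tetrahydronaphthalene
Conditions: Ph3PCH3Br, KOt-Bu, THF, 0 °C to rt
Reagents that add atoms: methyltriphenylphosphonium bromide, C[P+](c1ccccc1)(c1ccccc1)c1ccccc1.[Br-]
Why: Wittig methylenation of an aryl ketone; the aryl bromide is inert to the ylide.

Step 2
Reactants: 2 5-bromo-1-methylidene-1,2,3,4-tetrahydronaphthalene
Product: 3 1-bromo-5,7,8,9-tetrahydro-6H-benzo[7]annulen-6-one
Conditions: PhI(OH)OTs (HTIB), MeOH–H2O 95:5, rt
Reagents that add atoms: water, O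
Why: Iodine(III)-mediated oxidative rearrangement of an exocyclic styrene: the aryl carbon migrates to the former methylene with loss of iodobenzene, so the ring grows by one carbon and the ketone ends at the homobenzylic position (future C9), regiospecifically.

Step 3
Reactants: 3 1-bromo-5,7,8,9-tetrahydro-6H-benzo[7]annulen-6-one
Product: 4 1-bromo-5,7,8,9-tetrahydrospiro[benzo[7]annulene-6,2'-[1,3]dioxolane]
Conditions: HOCH2CH2OH, TsOH (cat.), benzene, reflux, Dean–Stark
Reagents that add atoms: ethylene glycol, OCCO
Why: Acid-catalysed ketalisation masks the ketone for the dissolving-metal step.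

Step 4
Reactants: 4 1-bromo-5,7,8,9-tetrahydrospiro[benzo[7]annulene-6,2'-[1,3]dioxolane]; 5 (S)-2-(methoxymethyl)pyrrolidine
Product: 6 [(2S)-2-(methoxymethyl)pyrrolidin-1-yl](5,7,8,9-tetrahydrospiro[benzo[7]annulene-6,2'-[1,3]dioxolan]-1-yl)methanone
Conditions: Pd(OAc)2 (3 mol %), Xantphos (6 mol %), CO (1 atm), Na2CO3, toluene, 90 °C
Reagents that add atoms: carbon monoxide, [C-]#[O+]
Why: Palladium-catalysed aminocarbonylation of an aryl bromide installs the future C19 and the chiral auxiliary in one operation.

Step 5
Reactants: 6 [(2S)-2-(methoxymethyl)pyrrolidin-1-yl](5,7,8,9-tetrahydrospiro[benzo[7]annulene-6,2'-[1,3]dioxolan]-1-yl)methanone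
Product: 8 [(2S)-2-(methoxymethyl)pyrrolidin-1-yl][(1S)-1-methyl-1,4,5,7,8,9-hexahydrospiro[benzo[7]annulene-6,2'-[1,3]dioxolan]-1-yl]methanone, via potassium amide enolate 7 (not isolated)
Conditions: K, NH3–THF, t-BuOH (1 equiv), −78 °C; piperylene; MeI, −78 °C to rt
Reagents that add atoms: iodomethane, CI
Why: Asymmetric Birch reduction–alkylation of a chiral benzamide: ipso/para reduction gives the amide enolate, and methyl iodide enters at C4 on the face left open by the potassium-bound methoxymethyl arm of the auxiliary, which sets the C4 quaternary centre.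

Step 6
Reactants: 8 [(2S)-2-(methoxymethyl)pyrrolidin-1-yl][(1S)-1-methyl-1,4,5,7,8,9-hexahydrospiro[benzo[7]annulene-6,2'-[1,3]dioxolan]-1-yl]methanone
Product: 9 [(2S)-2-(methoxymethyl)pyrrolidin-1-yl][(1S)-1-methyl-1,2,3,4,5,7,8,9-octahydrospiro[benzo[7]annulene-6,2'-[1,3]dioxolan]-1-yl]methanone
Conditions: H2 (1 atm), RhCl(PPh3)3 (5 mol %), benzene–EtOH, rt
Reagents that add atoms: none
Why: Homogeneous rhodium hydrogenation reduces the cis-disubstituted C2=C3 alkene and leaves the tetrasubstituted C5=C10 alkene, so only one alkene is present for the cationic step that follows.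

Step 7
Reactants: 9 [(2S)-2-(methoxymethyl)pyrrolidin-1-yl][(1S)-1-methyl-1,2,3,4,5,7,8,9-octahydrospiro[benzo[7]annulene-6,2'-[1,3]dioxolan]-1-yl]methanone
Product: 11 AB keto-lactone (9-oxo-19,10-olide of the icetexane C1–C10/C18–C20 fragment; 4S, H-5 α, O–C10 and C19 β, 4-CH3 α), via cyclic iminium ether tosylate 10 (not isolated)
Conditions: TsOH·H2O (2.5 equiv), toluene, 80 °C; then aq. NaHCO3
Reagents that add atoms: water, O
Why: Acid-mediated lactonisation of a β,γ-unsaturated tertiary amide: the ketal is hydrolysed, C5 is protonated on the α face (directly or through the C10=C20 enone) and the amide oxygen closes on C10 from the β face, after which hydrolysis of the iminium ether releases the auxiliary; C10 is fixed by the one-atom tether from C4, and C5 by anti addition, which also places C6 equatorial on ring A (the more stable fusion).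

Step 8
Reactants: 11 AB keto-lactone
Product: 13 AB lactone Δ8-en-9-yl trifluoromethanesulfonate, via potassium C8-enolate 12 (not isolated)
Conditions: KHMDS, THF, −78 °C; N-(5-chloro-2-pyridyl)triflimide, −78 °C
Reagents that add atoms: N-(5-chloro-2-pyridyl)bis(trifluoromethanesulfonimide), O=S(=O)(N(c1ccc(Cl)cn1)S(=O)(=O)C(F)(F)F)C(F)(F)F
Why: Kinetic enolisation with a bulky amide base removes a C8 proton, not a proton of the neopentyl C20 next to quaternary C10, and the enolate is triflated cold before it can equilibrate (regioselective enol triflate formation).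

Step 9
Reactants: 13 AB lactone Δ8-en-9-yl trifluoromethanesulfonate
Product: 14 9-iodo-Δ8 AB lactone (alkenyl iodide)
Conditions: Ni(cod)2 (10 mol %), NaI, DMA–THF 1:3, rt
Reagents that add atoms: sodium iodide, [Na+].[I-]
Why: Nickel-catalysed triflate-to-iodide exchange of an enol triflate (oxidative addition, halide exchange, reductive elimination) keeps the alkene in place and tolerates the lactone.

Step 10
Reactants: 15 diisopropyl squarate; 16 isopropylmagnesium chloride
Product: 18 3-isopropoxy-4-isopropylcyclobut-3-ene-1,2-dione, via squarate mono-adduct 17 (not isolated)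
Conditions: i-PrMgCl, THF, −78 °C; then 12 M HCl (cat.), CH2Cl2, rt
Reagents that add atoms: water, O
Why: 1,2-Addition of the Grignard reagent to one squarate carbonyl, then acid-induced loss of isopropanol with allylic transposition, is the standard route to 3-alkoxy-4-alkylcyclobutenediones.

Step 11
Reactants: 14 9-iodo-Δ8 AB lactone; 18 3-isopropoxy-4-isopropylcyclobut-3-ene-1,2-dione
Product: 20 4-hydroxy-3-isopropoxy-2-isopropyl-4-(AB lactone Δ8-en-9-yl)cyclobut-2-en-1-one (both carbinol epimers), via alkenylmagnesium chloride 19 (not isolated)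
Conditions: i-PrMgCl·LiCl, THF, 0 °C to rt; then 18, −78 °C; aq. NH4Cl
Reagents that add atoms: none
Why: Iodine–magnesium exchange tolerates the hindered, non-enolisable lactone, and the alkenylmagnesium adds to the more electrophilic carbonyl (the one beside the alkoxy carbon, not the vinylogous ester carbonyl), which fixes the C11/C12/C13/C14 pattern; the carbinol centre forms as both epimers, and both are used.

Step 12
Reactants: 20 4-hydroxy-3-isopropoxy-2-isopropyl-4-(AB lactone Δ8-en-9-yl)cyclobut-2-en-1-one
Product: 23 11,14-dihydroxy-12-isopropoxyicetexa-8,11,13-trien-19,10-olide, via dienylketene 21 (not isolated), via cyclohexa-2,4-dienone 22 (not isolated)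
Conditions: toluene (degassed), 110 °C, Ar
Reagents that add atoms: none
Why: Thermal conrotatory four-electron opening of the cyclobutenone breaks C11–C14 and gives dienylketene 21; the donor hydroxyl rotates outward, so the cycloheptenyl group turns inward and C8 lies beside the ketene carbon C14. A disrotatory six-electron electrocyclisation then forms C8–C14 and closes the six-membered ring C as dienone 22, which enolises to the aromatic hydroquinone 23. The closest known reaction is the Moore rearrangement of 4-alkenyl-4-hydroxycyclobutenones. No stereocentre is created that persists: C11 becomes sp2, so both carbinol epimers converge, and the transient C8 centre is lost on tautomerisation. The step needs outward rotation of the hydroxyl and one orientation of ring C relative to C7 and C20; the first is inherent to a 4-hydroxyl donor, the second was fixed by the carbonyl selectivity of step 11 and the alkene position set in step 8. Neutral heating spares the lactone, and 23 is carried on without exposure to air.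

Step 13
Reactants: 23 11,14-dihydroxy-12-isopropoxyicetexa-8,11,13-trien-19,10-olide
Product: 24 12-isopropoxy-11,14-dimethoxyicetexa-8,11,13-trien-19,10-olide
Conditions: MeI, Cs2CO3, DMF (degassed), rt
Reagents that add atoms: iodomethane, CI
Why: Williamson methylation of both phenols protects the hydroquinone against premature oxidation; the lactone has no α-hydrogen and tolerates carbonate.

Step 14
Reactants: 24 12-isopropoxy-11,14-dimethoxyicetexa-8,11,13-trien-19,10-olide
Product: 25 7α-acetoxy-12-isopropoxy-11,14-dimethoxyicetexa-8,11,13-trien-19,10-olide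
Conditions: DDQ (1.1 equiv), AcOH, rt
Reagents that add atoms: acetic acid, CC(=O)O
Why: DDQ benzylic acetoxylation of an alkoxyarene: hydride leaves from C7, which is para to O12 and ortho to O14 (C20 is neopentyl, only ortho-activated and next to the acyloxy-bearing C10), and acetic acid captures the cation on the α face because the lactone bridge covers the β face, which sets C7.

Step 15
Reactants: 25 7α-acetoxy-12-isopropoxy-11,14-dimethoxyicetexa-8,11,13-trien-19,10-olide
Product: 26 7α-acetoxy-12-isopropoxyicetexa-8,12-diene-11,14-dion-19,10-olide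
Conditions: CAN (2.5 equiv), MeCN–H2O, 0 °C
Reagents that add atoms: water, O
Why: Cerium(IV) oxidative demethylation of the para-dimethoxy pair gives the p-quinone; the isopropyl ether and the acetate are retained.

Step 16
Reactants: 26 7α-acetoxy-12-isopropoxyicetexa-8,12-diene-11,14-dion-19,10-olide
Product: 27 7α-acetoxy-6,7-dihydroicetexone
Conditions: BCl3 (2 equiv), CH2Cl2, −78 °C; pH 7 buffer
Reagents that add atoms: none
Why: Boron trichloride cleaves the secondary alkyl vinylogous ester at O12 (Lewis-acid ether cleavage assisted by chelation to the C11 carbonyl) at a temperature at which the acetate and the lactone should persist.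

**Compound list**
1 | 5-bromo-1-tetralone | O=C1CCCc2c(Br)cccc21 | starting material
2 | 5-bromo-1-methylidene-1,2,3,4-tetrahydronaphthalene | C=C1CCCc2c(Br)cccc21 | intermediate
3 | 1-bromo-5,7,8,9-tetrahydro-6H-benzo[7]annulen-6-one | O=C1CCCc2c(Br)cccc2C1 | intermediate
4 | 1-bromo-5,7,8,9-tetrahydrospiro[benzo[7]annulene-6,2'-[1,3]dioxolane] | Brc1cccc2c1CCCC1(C2)OCCO1 | intermediate
5 | (S)-2-(methoxymethyl)pyrrolidine | COC[C@@H]1CCCN1 | starting material
6 | [(2S)-2-(methoxymethyl)pyrrolidin-1-yl](5,7,8,9-tetrahydrospiro[benzo[7]annulene-6,2'-[1,3]dioxolan]-1-yl)methanone | COC[C@@H]1CCCN1C(=O)c1cccc2c1CCCC1(C2)OCCO1 | intermediate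
7 | potassium amide enolate of the 1,4-dihydrobenzamide (not isolated) | COC[C@@H]1CCCN1C(O[K])=C1C=CCC2=C1CCCC1(C2)OCCO1 | intermediate
8 | [(2S)-2-(methoxymethyl)pyrrolidin-1-yl][(1S)-1-methyl-1,4,5,7,8,9-hexahydrospiro[benzo[7]annulene-6,2'-[1,3]dioxolan]-1-yl]methanone | COC[C@@H]1CCCN1C(=O)[C@@]1(C)C=CCC2=C1CCCC1(C2)OCCO1 | intermediate
9 | [(2S)-2-(methoxymethyl)pyrrolidin-1-yl][(1S)-1-methyl-1,2,3,4,5,7,8,9-octahydrospiro[benzo[7]annulene-6,2'-[1,3]dioxolan]-1-yl]methanone | COC[C@@H]1CCCN1C(=O)[C@@]1(C)CCCC2=C1CCCC1(C2)OCCO1 | intermediate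
10 | cyclic iminium ether tosylate of the keto-lactone, N = (S)-2-(methoxymethyl)pyrrolidinium (not isolated) | C1C[C@@H]2[C@]3(CCC[C@]2(C)C(=[N+]4CCC[C@H]4COC)O3)CC(=O)C1.Cc1ccc(cc1)S(=O)(=O)[O-] | intermediate
11 | AB keto-lactone (9-oxo-19,10-olide; 4S, H-5 α, lactone β) | C1C[C@@H]2[C@]3(CCC[C@]2(C)C(=O)O3)CC(=O)C1 | intermediate
12 | potassium C8-enolate of 11 (not isolated) | C1C[C@@H]2[C@]3(CCC[C@]2(C)C(=O)O3)CC(O[K])=C1 | intermediate
13 | AB lactone Δ8-en-9-yl trifluoromethanesulfonate | C1C[C@@H]2[C@]3(CCC[C@]2(C)C(=O)O3)CC(OS(=O)(=O)C(F)(F)F)=C1 | intermediate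
14 | 9-iodo-Δ8 AB lactone | C1C[C@@H]2[C@]3(CCC[C@]2(C)C(=O)O3)CC(I)=C1 | intermediate
15 | diisopropyl squarate | CC(C)OC1=C(OC(C)C)C(=O)C1=O | starting material
16 | isopropylmagnesium chloride | CC(C)[Mg]Cl | starting material
17 | 4-hydroxy-2,3-diisopropoxy-4-isopropylcyclobut-2-en-1-one (racemic, not isolated) | CC(C)OC1=C(OC(C)C)C(O)(C(C)C)C1=O | intermediate
18 | 3-isopropoxy-4-isopropylcyclobut-3-ene-1,2-dione | CC(C)OC1=C(C(C)C)C(=O)C1=O | intermediate
19 | AB lactone Δ8-en-9-ylmagnesium chloride (not isolated) | C1C[C@@H]2[C@]3(CCC[C@]2(C)C(=O)O3)CC([Mg]Cl)=C1 | intermediate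
20 | 4-hydroxy-3-isopropoxy-2-isopropyl-4-(AB lactone Δ8-en-9-yl)cyclobut-2-en-1-one (carbinol centre as both epimers, left undefined) | C1C[C@@H]2[C@]3(CCC[C@]2(C)C(=O)O3)CC(=C1)C1(O)C(OC(C)C)=C(C(C)C)C1=O | intermediate
21 | dienylketene, C9 cis to C13 across C11=C12 (not isolated) | CC(C)C(=C=O)/C(OC(C)C)=C(/O)C1=CCC[C@@H]2[C@]3(CCC[C@]2(C)C(=O)O3)C1 | intermediate
22 | cyclohexa-2,4-dienone, C8 sp3 and transient, configuration undefined (not isolated) | C1C[C@@H]2[C@]3(CCC[C@]2(C)C(=O)O3)CC2=C(O)C(OC(C)C)=C(C(C)C)C(=O)C12 | intermediate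
23 | 11,14-dihydroxy-12-isopropoxyicetexa-8,11,13-trien-19,10-olide | C1C[C@@H]2[C@]3(CCC[C@]2(C)C(=O)O3)Cc2c1c(O)c(C(C)C)c(OC(C)C)c2O | intermediate
24 | 12-isopropoxy-11,14-dimethoxyicetexa-8,11,13-trien-19,10-olide | C1C[C@@H]2[C@]3(CCC[C@]2(C)C(=O)O3)Cc2c1c(OC)c(C(C)C)c(OC(C)C)c2OC | intermediate
25 | 7α-acetoxy-12-isopropoxy-11,14-dimethoxyicetexa-8,11,13-trien-19,10-olide | CC(=O)O[C@@H]1C[C@@H]2[C@]3(CCC[C@]2(C)C(=O)O3)Cc2c1c(OC)c(C(C)C)c(OC(C)C)c2OC | intermediate
26 | 7α-acetoxy-12-isopropoxyicetexa-8,12-diene-11,14-dion-19,10-olide | CC(=O)O[C@@H]1C[C@@H]2[C@]3(CCC[C@]2(C)C(=O)O3)CC2=C1C(=O)C(C(C)C)=C(OC(C)C)C2=O | intermediate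
27 | 7α-acetoxy-6,7-dihydroicetexone | CC(=O)O[C@@H]1C[C@@H]2[C@]3(CCC[C@]2(C)C(=O)O3)CC2=C1C(=O)C(C(C)C)=C(O)C2=O | target

**Count and risks**
Total steps: 16. Longest linear sequence: 15 (1 to 27 through steps 1–9 and 11–16; step 10 is a one-step side branch).

Step 14. What may go wrong: acetate may attack the C7 cation on the β face, the cation may lose H-6 to give the 6,7-alkene, or the benzylic acetate may be oxidised a second time. The fallback separates oxidation from stereocontrol. It sets out from 24: excess DDQ in aqueous dioxane should give the 7-oxo arene F1; sodium borohydride in methanol, with hydride arriving on the open α face, should give the 7β-alcohol F2; Mitsunobu esterification with acetic acid (PPh3, DIAD) inverts C7 and returns to the route at 25.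

Step 16. What may go wrong: under the Lewis acid, once O12 is freed, C7 may ionise with loss of acetic acid and the 6,7-alkene may form. The fallback removes the isopropyl group before the acetate exists. It sets out from 24: boron trichloride at −78 °C should give the 12-phenol F3; DDQ in acetic acid oxidises this para-alkylphenol to its quinone methide, which takes up acetic acid at C7 from the α face to give the 7α-acetoxy-12-phenol F4; cerium(IV) ammonium nitrate then oxidises F4 directly to 27, so the labile acetate never meets boron trichloride.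

Step 8. What may go wrong: some deprotonation at C20 would be followed by β-elimination of the lactone carboxylate, and proton exchange between enolate and ketone would erode the regiochemistry. The fallback avoids a free metal enolate under strongly basic conditions. It sets out from 11: soft enolisation with TMSOTf and triethylamine should give the less hindered C8 silyl enol ether F5, which is isolated; caesium fluoride with N-phenyltriflimide in DME then unmasks the enolate regiospecifically in the presence of the triflating agent and returns to the route at 13.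

**Further compounds**
F1 | step 14 | 12-isopropoxy-11,14-dimethoxy-7-oxoicetexa-8,11,13-trien-19,10-olide | O=C1C[C@@H]2[C@]3(CCC[C@]2(C)C(=O)O3)Cc2c1c(OC)c(C(C)C)c(OC(C)C)c2OC
F2 | step 14 | 7β-hydroxy-12-isopropoxy-11,14-dimethoxyicetexa-8,11,13-trien-19,10-olide | O[C@H]1C[C@@H]2[C@]3(CCC[C@]2(C)C(=O)O3)Cc2c1c(OC)c(C(C)C)c(OC(C)C)c2OC
F3 | step 16 | 12-hydroxy-11,14-dimethoxyicetexa-8,11,13-trien-19,10-olide | C1C[C@@H]2[C@]3(CCC[C@]2(C)C(=O)O3)Cc2c1c(OC)c(C(C)C)c(O)c2OC
F4 | step 16 | 7α-acetoxy-12-hydroxy-11,14-dimethoxyicetexa-8,11,13-trien-19,10-olide | CC(=O)O[C@@H]1C[C@@H]2[C@]3(CCC[C@]2(C)C(=O)O3)Cc2c1c(OC)c(C(C)C)c(O)c2OC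
F5 | step 8 | AB lactone Δ8-en-9-yl trimethylsilyl ether | C1C[C@@H]2[C@]3(CCC[C@]2(C)C(=O)O3)CC(O[Si](C)(C)C)=C1
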